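**Retrosynthetic overview**
1. Ring A, the ten-membered carbocycle, is closed last at C4=C5 by ring-closing metathesis of a bis-vinyl precursor. Every other ring is closed through a C–O bond.
2. Ring C, the cis-oxirane, comes from C3–O displacement in a syn-chlorohydrin made by asymmetric γ-chloroallylboration of a C2 enal.
3. Ring B, the α-methylene-γ-lactone, is the pivotal disconnection: the C6–O bond forms by dehydrogenative, dealkylative allylic lactonisation of a tert-butyl 2-methylene-3-propenyl ester. This sets C6 and turns the propenyl group into the metathesis vinyl group.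
4. The C8–O bond is made by acylation with (2S,3S)-epoxyangelic acid (ring D, from a Sharpless epoxidation). The C7–C8 bond comes from an indium Barbier coupling of a dienyl bromide with an α-acetoxy aldehyde, so C7 and C8 are relayed from C9.
5. The C9–OAc bond is made by enantioselective Rh-catalysed addition of acetic acid to a 1,4-enyne obtained by a Wittig reaction. Ring order: D, B, C, A.

Locants (germacrane type):
- C1 is the enoate CH and C10 is the carbon bearing CO2Me (C14).
- C2/C3 are the oxirane carbons and C4=C5 is the cis-alkene.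
- C6 is the lactone O–CH and C7 is the ring-fusion CH.
- C8 bears the epoxyangelate and C9 bears OAc.
- C11/C12/C13 are the lactone α-C, C=O and =CH2.
- The target is 2R,3S,6R,7S,8S,9R,2'S,3'S with 1(10)E and 4Z.

Assumption: the sense of induction of [Rh(cod)Cl]2/(S,S)-Cp-DIOP is carried over from simple alkyl alkynes. If it is reversed for 13, the (R,R)-ligand is used.

**Step 1**
Reactants: 1 (E)-but-2-enal; 2 tert-butyl acrylate
Product: 3 tert-butyl (4E)-3-hydroxy-2-methylidenehex-4-enoate (racemic)
Conditions: DABCO (1 equiv), 1,4-dioxane/H2O 1:1, rt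
Reagents that add atoms: none
Why: Morita–Baylis–Hillman reaction, in which the DABCO-derived enolate of 2 attacks the aldehyde carbon of 1 in 1,2-fashion; the racemic carbinol centre is erased in step 2.

**Step 2**
Reactants: 3 tert-butyl (4E)-3-hydroxy-2-methylidenehex-4-enoate
Product: 4 tert-butyl (2Z,4E)-2-(bromomethyl)hexa-2,4-dienoate
Conditions: NBS, Me2S, CH2Cl2, 0 °C to rt
Reagents that add atoms: N-bromosuccinimide, O=C1CCC(=O)N1Br
Why: Corey–Kim-type activation of the alcohol and SN2' attack of bromide at the methylene carbon give the conjugated primary bromide, and minimised allylic strain puts the propenyl chain cis to CH2Br (2Z), as is general for Morita–Baylis–Hillman alcohols.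

**Step 3**
Reactants: 5 angelic acid
Product: 6 (Z)-2-methylbut-2-en-1-ol
Conditions: LiAlH4, Et2O, 0 °C to rt
Reagents that add atoms: none
Why: Hydride 1,2-reduction of the carboxylic acid, which leaves the Z-alkene untouched.

**Step 4**
Reactants: 6 (Z)-2-methylbut-2-en-1-ol
Product: 7 [(2R,3S)-2,3-dimethyloxiran-2-yl]methanol
Conditions: Ti(OiPr)4 (10 mol%), D-(−)-diethyl tartrate (12 mol%), t-BuOOH, 4 Å MS, CH2Cl2, −20 °C
Reagents that add atoms: tert-butyl hydroperoxide, CC(C)(C)OO
Why: Sharpless asymmetric epoxidation, in which the D-(−)-tartrate catalyst selects the alkene face that gives 2R,3S and syn oxygen transfer to the Z-alkene keeps CH2OH and the C3 methyl group cis.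

**Step 5**
Reactants: 7 [(2R,3S)-2,3-dimethyloxiran-2-yl]methanol
Product: 8 (2S,3S)-2,3-dimethyloxirane-2-carboxylic acid (epoxyangelic acid)
Conditions: RuCl3·xH2O (2 mol%), NaIO4, MeCN/EtOAc/H2O, 0 °C to rt
Reagents that add atoms: sodium periodate, [Na+].[O-]I(=O)(=O)=O
Why: RuO4-catalysed oxidation of the primary alcohol to the acid, which touches no stereocentre (the C2 descriptor changes only through ligand priorities).

**Step 6**
Reactants: 9 methyl (triphenyl-λ5-phosphanylidene)acetate; 10 3-bromoprop-1-yne; 11 2,2-dimethoxyacetaldehyde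
Product: 13 methyl (2E)-4,4-dimethoxy-2-(prop-2-yn-1-yl)but-2-enoate, via alkylated ylide 12 (not isolated)
Conditions: 9 (2 equiv), 10, EtOAc, 60 °C; then 11 (60% aq.), rt to 40 °C
Reagents that add atoms: none
Why: C-alkylation of the stabilised ylide with transylidation by the second equivalent of 9, then a Wittig olefination whose α-branched stabilised ylide places the acetal carbon trans to CO2Me (the 1(10)E geometry of the target).

**Step 7**
Reactants: 13 methyl (2E)-4,4-dimethoxy-2-(prop-2-yn-1-yl)but-2-enoate; 14 acetic acid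
Product: 15 methyl (2E)-2-[(1S)-1-acetoxyprop-2-en-1-yl]-4,4-dimethoxybut-2-enoate
Conditions: [Rh(cod)Cl]2 (2.5 mol%), (S,S)-Cp-DIOP (5 mol%), 14 (2 equiv), ClCH2CH2Cl, 70 °C
Reagents that add atoms: none
Why: Rhodium-catalysed redox-neutral hydro-oxycarbonylation of a terminal alkyne (alkyne-to-allene isomerisation, hydrometalation to a π-allyl rhodium species, C–O reductive elimination at the substituted terminus) gives the branched allylic acetate, and the chiral diphosphine sets C9 (9S here, 9R in the target by priority change).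

**Step 8**
Reactants: 15 methyl (2E)-2-[(1S)-1-acetoxyprop-2-en-1-yl]-4,4-dimethoxybut-2-enoate
Product: 16 methyl (2E)-2-[(1R)-1-acetoxy-2-oxoethyl]-4,4-dimethoxybut-2-enoate
Conditions: O3 (1.0 equiv), CH2Cl2, −78 °C; Me2S; used crude
Reagents that add atoms: ozone, [O-][O+]=O
Why: Ozonolysis with reductive work-up cleaves the monosubstituted vinyl group in preference to the trisubstituted, doubly deactivated enoate and leaves C9 untouched.

**Step 9**
Reactants: 16 methyl (2E)-2-[(1R)-1-acetoxy-2-oxoethyl]-4,4-dimethoxybut-2-enoate; 4 tert-butyl (2Z,4E)-2-(bromomethyl)hexa-2,4-dienoate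
Product: 17 1-tert-butyl 7-methyl (3R,4S,5R,6E)-5-acetoxy-6-(2,2-dimethoxyethylidene)-4-hydroxy-2-methylidene-3-[(1E)-prop-1-en-1-yl]heptanedioate (7R,8S,9R)
Conditions: indium powder, THF/H2O 1:1, 0 °C to rt
Reagents that add atoms: none
Why: Aqueous indium Barbier allylation at the γ-carbon of the dienyl bromide, in which the 2Z geometry gives the C7/C8 syn adduct through a chair transition state and polar Felkin–Anh attack anti to the C9 acetoxy group gives the C8/C9 anti relationship; the tert-butyl ester does not lactonise.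

**Step 10**
Reactants: 17 seco-alcohol (7R,8S,9R); 8 (2S,3S)-2,3-dimethyloxirane-2-carboxylic acid
Product: 18 1-tert-butyl 7-methyl (3R,4S,5R,6E)-5-acetoxy-6-(2,2-dimethoxyethylidene)-4-{[(2S,3S)-2,3-dimethyloxirane-2-carbonyl]oxy}-2-methylidene-3-[(1E)-prop-1-en-1-yl]heptanedioate
Conditions: 2-methyl-6-nitrobenzoic anhydride, DMAP, Et3N, CH2Cl2, 0 °C to rt
Reagents that add atoms: none
Why: Shiina mixed-anhydride esterification acylates O8 with retention fast enough to outrun 1,2-acetyl migration, and material from the minor enantiomers of 8 or 15 is removed here as separable diastereomers.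

**Step 11**
Reactants: 18 seco-diester (7R,8S,9R,2'S,3'S)
Product: 19 methyl (2E)-2-{(1R,2S)-1-acetoxy-2-{[(2S,3S)-2,3-dimethyloxirane-2-carbonyl]oxy}-2-[(2R,3S)-2-ethenyl-4-methylidene-5-oxooxolan-3-yl]ethyl}-4,4-dimethoxybut-2-enoate (6R,7S,8S,9R)
Conditions: (PhSe)2 (10 mol%), 2,4,6-tris(4-methoxyphenyl)pyrylium tetrafluoroborate (5 mol%), air, MeCN, 465 nm LED, 23 °C
Reagents that add atoms: none
Why: Proposed new method: an aerobic selenium-π-acid/photoredox dehydrogenative lactonisation in which a tert-butyl ester, not a free acid, is the oxygen nucleophile; PhSe+ (from photo-oxidised (PhSe)2) reversibly forms a seleniranium ion only on the electron-rich C5=C6 propenyl bond; the ester C=O closes 5-exo at C6 anti to selenium through the conformer with H7 eclipsing the alkene, so C5 and the C8 branch end up trans (6R); the tert-butoxy oxocarbenium ion is drained irreversibly by loss of 2-methylpropene, whereas reversible capture by the C8/C9 ester carbonyls has no such exit; one-electron oxidation of the C5 selenide then triggers elimination towards C4–H, away from the C6–O bond, giving the vinyl group and returning PhSe+; the closest known reactions are the selenium-catalysed aerobic dehydrogenative lactonisation of free alkenoic acids and the dealkylative iodolactonisation of tert-butyl esters and carbonates.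

**Step 12**
Reactants: 19 vinyl lactone acetal (6R,7S,8S,9R)
Product: 20 methyl (2E)-2-{(1R,2S)-1-acetoxy-2-{[(2S,3S)-2,3-dimethyloxirane-2-carbonyl]oxy}-2-[(2R,3S)-2-ethenyl-4-methylidene-5-oxooxolan-3-yl]ethyl}-4-oxobut-2-enoate
Conditions: Et3SiOTf, 2,6-lutidine, CH2Cl2, 0 °C; then H2O
Reagents that add atoms: water, O
Why: Acetal cleavage through a silyl-triflate-generated lutidinium salt that is hydrolysed on adding water, a weakly basic method that spares the oxirane ester, the acetate and the α-methylene lactone.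

**Step 13**
Reactants: 20 vinyl lactone enal (6R,7S,8S,9R); 21 allyl chloride
Product: 23 methyl (2E)-3-[(2R,3S)-3-ethenyloxiran-2-yl]-2-{(1R,2S)-1-acetoxy-2-{[(2S,3S)-2,3-dimethyloxirane-2-carbonyl]oxy}-2-[(2R,3S)-2-ethenyl-4-methylidene-5-oxooxolan-3-yl]ethyl}prop-2-enoate, via syn-chlorohydrin 22 (not isolated)
Conditions: 21, LiN(c-C6H11)2, (−)-Ipc2BOMe, Et2O, −95 °C; BF3·OEt2; 20, −95 °C; 8-hydroxyquinoline, rt, filter; then DBU, CH2Cl2, 0 °C to rt
Reagents that add atoms: none
Why: Brown-type asymmetric allylboration with the (Z)-γ-chloroallylborane adds through a chair transition state to the Si face of the enal to give the 2R,3R syn-chlorohydrin, and base-induced intramolecular SN2 displacement (inversion at C3) closes the cis-oxirane 2R,3S.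

**Step 14**
Reactants: 23 bis-vinyl precursor (2R,3S,6R,7S,8S,9R)
Product: 24 target CNP0077533.1
Conditions: second-generation Grubbs catalyst RuCl2(=CHPh)(H2IMes)(PCy3) (10 mol%), 1,4-benzoquinone (20 mol%), CH2Cl2 (1 mM), 40 °C
Reagents that add atoms: none
Why: Ring-closing metathesis joins the only two monosubstituted alkenes (the 1,1-disubstituted acrylate and the trisubstituted enoate are spectators); the ring-cis C1=C10 bond, the cis-oxirane and the trans-lactone pre-bend the chain so that the less strained 4Z ring forms under reversible conditions; 40 °C or below avoids Cope rearrangement of the cis-dialkenyl oxirane.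

**Compound list**
1 | (E)-but-2-enal | C/C=C/C=O | starting material
2 | tert-butyl acrylate | C=CC(=O)OC(C)(C)C | starting material
3 | tert-butyl (4E)-3-hydroxy-2-methylidenehex-4-enoate (racemic) | C/C=C/C(O)C(=C)C(=O)OC(C)(C)C | intermediate
4 | tert-butyl (2Z,4E)-2-(bromomethyl)hexa-2,4-dienoate | C/C=C/C=C(\CBr)C(=O)OC(C)(C)C | intermediate
5 | angelic acid | C/C=C(/C)C(=O)O | starting material
6 | (Z)-2-methylbut-2-en-1-ol | C/C=C(/C)CO | intermediate
7 | [(2R,3S)-2,3-dimethyloxiran-2-yl]methanol | OC[C@@]1(C)O[C@H]1C | intermediate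
8 | (2S,3S)-2,3-dimethyloxirane-2-carboxylic acid | OC(=O)[C@@]1(C)O[C@H]1C | intermediate
9 | methyl (triphenyl-λ5-phosphanylidene)acetate | COC(=O)C=P(c1ccccc1)(c1ccccc1)c1ccccc1 | starting material
10 | 3-bromoprop-1-yne | C#CCBr | starting material
11 | 2,2-dimethoxyacetaldehyde | COC(OC)C=O | starting material
12 | methyl 2-(triphenyl-λ5-phosphanylidene)pent-4-ynoate | COC(=O)C(CC#C)=P(c1ccccc1)(c1ccccc1)c1ccccc1 | intermediate
13 | methyl (2E)-4,4-dimethoxy-2-(prop-2-yn-1-yl)but-2-enoate | COC(OC)/C=C(/C(=O)OC)CC#C | intermediate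
14 | acetic acid | CC(=O)O | starting material
15 | methyl (2E)-2-[(1S)-1-acetoxyprop-2-en-1-yl]-4,4-dimethoxybut-2-enoate | COC(OC)/C=C(/C(=O)OC)[C@@H](OC(C)=O)C=C | intermediate
16 | methyl (2E)-2-[(1R)-1-acetoxy-2-oxoethyl]-4,4-dimethoxybut-2-enoate | COC(OC)/C=C(/C(=O)OC)[C@@H](OC(C)=O)C=O | intermediate
17 | seco-alcohol (7R,8S,9R), name as in step 9 | COC(OC)/C=C(/C(=O)OC)[C@@H](OC(C)=O)[C@@H](O)[C@@H](C(=C)C(=O)OC(C)(C)C)/C=C/C | intermediate
18 | seco-diester (7R,8S,9R,2'S,3'S), name as in step 10 | COC(OC)/C=C(/C(=O)OC)[C@@H](OC(C)=O)[C@@H](OC(=O)[C@@]1(C)O[C@H]1C)[C@@H](C(=C)C(=O)OC(C)(C)C)/C=C/C | intermediate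
19 | vinyl lactone acetal (6R,7S,8S,9R), name as in step 11 | COC(OC)/C=C(/C(=O)OC)[C@@H](OC(C)=O)[C@@H](OC(=O)[C@@]1(C)O[C@H]1C)[C@@H]1[C@@H](C=C)OC(=O)C1=C | intermediate
20 | vinyl lactone enal (6R,7S,8S,9R), name as in step 12 | O=C/C=C(/C(=O)OC)[C@@H](OC(C)=O)[C@@H](OC(=O)[C@@]1(C)O[C@H]1C)[C@@H]1[C@@H](C=C)OC(=O)C1=C | intermediate
21 | allyl chloride | C=CCCl | starting material
22 | syn-chlorohydrin, methyl (2E,4R,5R)-5-chloro-4-hydroxyhepta-2,6-dienoate carrying at C2 the same (1R,2S)-diacyloxy-lactonyl-ethyl group as 20 | C=C[C@@H](Cl)[C@H](O)/C=C(/C(=O)OC)[C@@H](OC(C)=O)[C@@H](OC(=O)[C@@]1(C)O[C@H]1C)[C@@H]1[C@@H](C=C)OC(=O)C1=C | intermediate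
23 | bis-vinyl precursor (2R,3S,6R,7S,8S,9R), name as in step 13 | C=C[C@@H]1O[C@@H]1/C=C(/C(=O)OC)[C@@H](OC(C)=O)[C@@H](OC(=O)[C@@]1(C)O[C@H]1C)[C@@H]1[C@@H](C=C)OC(=O)C1=C | intermediate
24 | CNP0077533.1, methyl (1(10)E,4Z,2R,3S,6R,7S,8S,9R)-9-acetoxy-2,3-epoxy-8-[(2S,3S)-epoxyangeloyloxy]-15-norgermacra-1(10),4,11(13)-trien-12,6-olid-14-oate | C=C1C(=O)O[C@@H]2/C=C\[C@@H]3O[C@@H]3/C=C(/C(=O)OC)[C@@H](OC(C)=O)[C@@H](OC(=O)[C@@]3(C)O[C@H]3C)[C@@H]12 | target

**Step count**
Total steps: 14. Longest linear sequence: 9 (steps 6 to 14, from 9, 10 and 11).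

**Three steps most likely to fail**

Step 11 (new lactonisation). The risks are low nucleophilicity of the ester carbonyl, an insufficient trans/cis ratio at C6, and photo-oxidative damage.
- The fallback sets out from 18 and returns at 20, so it replaces steps 11 and 12.
- Me3SiOTf/2,6-lutidine in CH2Cl2 at 0 °C, then water, unmasks the tert-butyl ester and the acetal together. This gives the (7R,8S,9R)-2-methylidene-3-propenyl acid aldehyde F1.
- The known oxidative cyclisation of 4-alkenoic acids then converts F1 directly into 20. Conditions are Pd(OAc)2 (10 mol%), NaOAc, DMSO and O2 at rt. The mechanism is oxypalladation by divalent palladium at C6 followed by β-hydride elimination towards the methyl group.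

Step 14 (ten-membered ring closure). The risks are ring strain, E/Z control, oligomerisation, and thermal rearrangement of the cis-dialkenyl oxirane.
- The fallback changes the order of ring formation. It sets out from 22 and returns at 24.
- Compound 22 is isolated after the 8-hydroxyquinoline work-up, with no DBU added.
- The conformationally freer chlorohydrin is cyclised with RuCl2(=CHPh)(H2IMes)(PCy3) at 1 mM in CH2Cl2. This gives the macrocyclic (4Z,2R,3R)-chlorohydrin F2.
- DBU in CH2Cl2 at 0 °C then closes the oxirane by transannular SN2 displacement as the last step.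

Step 9 (three contiguous centres from a labile α-acetoxy aldehyde). The risks are geometric leakage of the allylindium species, modest Felkin selectivity, and isomerisation of 16 in water.
- The fallback replaces the Barbier reagent with a configurationally stable allylboronate. It sets out from 4 and returns at 17.
- Borylation of 4 with B2pin2 and Pd2(dba)3 in toluene gives tert-butyl (2E,4E)-2-[(pinacolatoboryl)methyl]hexa-2,4-dienoate F3.
- F3 reacts with 16 in anhydrous toluene at 40 °C through a closed chair transition state. The stereospecific syn adduct 17 is released on aqueous work-up.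

**Further compounds**
F1 | step 11 | (3R,4S,5R,6E)-5-acetoxy-4-{[(2S,3S)-2,3-dimethyloxirane-2-carbonyl]oxy}-6-(methoxycarbonyl)-2-methylidene-8-oxo-3-[(1E)-prop-1-en-1-yl]oct-6-enoic acid | O=C/C=C(/C(=O)OC)[C@@H](OC(C)=O)[C@@H](OC(=O)[C@@]1(C)O[C@H]1C)[C@@H](C(=C)C(=O)O)/C=C/C
F2 | step 14 | macrocyclic chlorohydrin, the 3-chloro-2-hydroxy (2R,3R) analogue of 24 | C=C1C(=O)O[C@@H]2/C=C\[C@@H](Cl)[C@H](O)/C=C(/C(=O)OC)[C@@H](OC(C)=O)[C@@H](OC(=O)[C@@]3(C)O[C@H]3C)[C@@H]12
F3 | step 9 | tert-butyl (2E,4E)-2-[(4,4,5,5-tetramethyl-1,3,2-dioxaborolan-2-yl)methyl]hexa-2,4-dienoate | C/C=C/C=C(\CB1OC(C)(C)C(C)(C)O1)C(=O)OC(C)(C)C
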